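## Retrosynthetic overview

1. The strategy rests on the C2–C3 bond of the seven-membered ring C1(O-ester)–C2–C3(Me)=C4–C5(=O)–C6(Me)–C10(H). It joins the C2 methylene, which is β to the C1 oxygen, to the methyl-bearing alkene carbon C3. A C2 organometallic would expel the C1 oxygen, so the bond is made from two iodides under reductive nickel catalysis.
2. Target ⇐ C1 veratroylation and C5 allylic oxidation of a bicyclic triol ⇐ C2–C3 closure of a Z-alkenyl iodide (C3) onto a primary iodide (C2), both carried by a trans-1,2-disubstituted cyclopentane (five-membered ring C6–C7–C8–C9(OH, iPr)–C10).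
3. Z-iodoalkene ⇐ hydroxyl-directed trans-hydroalumination of the C5 propargylic alcohol; C9 carbinol ⇐ isopropylcerium addition; C10–C1 ⇐ anti-aldol of a 4,4-disubstituted cyclopentenone with a protected glycolaldehyde.
4. Quaternary C6 and the C5–C4≡C3 chain ⇐ one [2,3]-Wittig rearrangement of the but-2-ynyl ether of (S)-3-methylcyclopent-2-enol (from a CBS reduction).
5. Ring order: the five-membered ring comes with the starting material; the seven-membered ring is closed in step 15.

Key step: step 15

Remarks on the chemistry: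
- Atom numbers C1–C10 and all descriptors given for intermediates refer to the numbering of the target skeleton used above.
- Assumption: C5 is drawn as the epimer expected from the exo-alkynyl transition state of step 3. C5 ends as a ketone (step 17), so a minor C5 epimer can be carried along.
- Assumption: aldehyde 9 is bought as a catalogue compound.

## Route

Step 1
Reactants: 1 3-methylcyclopent-2-en-1-one
Product: 2 (S)-3-methylcyclopent-2-en-1-ol
Conditions: (R)-2-methyl-CBS-oxazaborolidine (C18H20BNO, 10 mol %), BH3·THF, THF, −20 °C; MeOH, then aqueous work-up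
Reagents that add atoms: none
Why: Corey–Bakshi–Shibata reduction, in which the (R)-oxazaborolidine–borane complex binds the carbonyl with the alkenyl arm as the large group and delivers hydride to one face, should set the S carbinol centre (later C8, the stereochemical source for C6).

Step 2
Reactants: 2 (S)-3-methylcyclopent-2-en-1-ol; 3 1-bromobut-2-yne
Product: 4 (S)-3-(but-2-yn-1-yloxy)-1-methylcyclopent-1-ene
Conditions: NaH, THF, 0 °C; then 3, Bu4NI (cat.), 0 °C → rt
Reagents that add atoms: none
Why: Williamson etherification of the sodium alkoxide with the primary propargylic bromide leaves the carbinol centre untouched.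

Step 3
Reactants: 4 (S)-3-(but-2-yn-1-yloxy)-1-methylcyclopent-1-ene
Product: 6 (1S)-1-[(1R)-1-methylcyclopent-2-en-1-yl]but-2-yn-1-ol, via lithiated propargylic ether 5 (not isolated)
Conditions: n-BuLi, THF, −78 → −40 °C; then H2O
Reagents that add atoms: none
Why: [2,3]-Wittig rearrangement of the α-oxy propargylic carbanion through a five-membered envelope on the ring face that carries the oxygen should transfer the C8–O configuration suprafacially to the quaternary C6, with the alkynyl group exo fixing C5, whose configuration is erased later.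

Step 4
Reactants: 6 (1S)-1-[(1R)-1-methylcyclopent-2-en-1-yl]but-2-yn-1-ol
Product: 7 triethylsilyl ether of 6 (5S,6R)
Conditions: Et3SiOTf, 2,6-lutidine, CH2Cl2, −78 → 0 °C
Reagents that add atoms: triethylsilyl trifluoromethanesulfonate, CC[Si](CC)(CC)OS(=O)(=O)C(F)(F)F
Why: Silylation with the silyl triflate and a hindered base covers the hindered propargylic hydroxyl before the oxidation and enolate steps.

Step 5
Reactants: 7 triethylsilyl ether of 6
Product: 8 (4R)-4-methyl-4-[(1S)-1-(triethylsilyloxy)but-2-yn-1-yl]cyclopent-2-en-1-one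
Conditions: CrO3, 3,5-dimethylpyrazole, CH2Cl2, −20 °C
Reagents that add atoms: chromium trioxide, O=[Cr](=O)=O
Why: Allylic C–H oxidation by the CrO3–3,5-dimethylpyrazole complex should give the C9 ketone, because C9 is the only allylic methylene (C6 is quaternary) and the silylated, neopentyl-flanked C5–H and the primary propargylic methyl should react more slowly.

Step 6
Reactants: 8 enone (5S,6R); 9 2-[(4-methoxybenzyl)oxy]acetaldehyde
Product: 11 anti-aldol adduct (1R,5S,6S,10S) of enone 8, via lithium dienolate 10 (not isolated)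
Conditions: LiN(i-Pr)2, THF, −78 °C; then 9, −78 °C; then AcOH, −78 °C
Reagents that add atoms: none
Why: Kinetic deprotonation can only occur at C10 (C6 is quaternary), and aldol addition of the E(O)-configured cyclic enolate through a Zimmerman–Traxler chair should give the anti C10/C1 relationship, with the aldehyde approaching the face opposite the bulky silyloxybutynyl group on C6 so that the C10 chain is trans to the C5 chain.

Step 7
Reactants: 11 anti-aldol adduct (1R,5S,6S,10S)
Product: 12 C1 tert-butyldimethylsilyl ether of 11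
Conditions: t-BuMe2SiOTf, 2,6-lutidine, CH2Cl2, −78 → 0 °C
Reagents that add atoms: tert-butyldimethylsilyl trifluoromethanesulfonate, CC(C)(C)[Si](C)(C)OS(=O)(=O)C(F)(F)F
Why: Low-temperature silylation of the aldol hydroxyl with the silyl triflate blocks retro-aldol and β-elimination in the basic steps that follow.

Step 8
Reactants: 12 C1 tert-butyldimethylsilyl ether of 11
Product: 13 saturated cyclopentanone (1R,5S,6S,10S)
Conditions: [(Ph3P)CuH]6 (5 mol %), PhMe2SiH, t-BuOH, toluene, rt
Reagents that add atoms: none
Why: Copper hydride conjugate reduction adds hydride to C7 of the enone only, the copper enolate being protonated by tert-butanol, and should leave the isolated internal alkyne, the benzyl-type ether and the silyl ethers intact; no stereocentre is formed.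

Step 9
Reactants: 13 saturated cyclopentanone; 14 isopropylmagnesium chloride
Product: 15 tertiary alcohol (1R,5S,6S,9R,10S)
Conditions: CeCl3 (anhydrous), 14, THF, −78 °C; then 13, −78 → 0 °C; then H2O
Reagents that add atoms: none
Why: 1,2-Addition of the weakly basic organocerium reagent, which suppresses enolisation and β-hydride reduction of the hindered ketone, should occur on the face opposite the vicinal C10 side chain and so place the isopropyl group trans to it and the C9 hydroxyl cis (9R).

Step 10
Reactants: 15 tertiary alcohol (1R,5S,6S,9R,10S)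
Product: 16 C5,C9-diol (1R,5S,6S,9R,10S)
Conditions: pyridinium p-toluenesulfonate (cat.), MeOH–CH2Cl2, 0 °C → rt
Reagents that add atoms: none
Why: Acid-catalysed methanolysis cleaves the triethylsilyl ether much faster than the tert-butyldimethylsilyl ether and frees the propargylic hydroxyl that must direct the next step.

Step 11
Reactants: 16 C5,C9-diol
Product: 18 Z-iodoalkene diol (1R,5R,6S,9R,10S), via alkenylalanate 17 (not isolated)
Conditions: NaAlH2(OCH2CH2OMe)2, THF, 0 °C → rt; EtOAc, −78 °C; I2, THF, −78 → 0 °C; aqueous potassium sodium tartrate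
Reagents that add atoms: iodine, [I][I]
Why: Hydroxyl-directed trans-hydroalumination of the propargylic alcohol delivers hydride to C4 and aluminium to C3 within a five-membered alkoxyalanate, and iodinolysis with retention should give the Z-iodoalkene with iodine cis to C5.

Step 12
Reactants: 18 Z-iodoalkene diol
Product: 19 C5,C9-bis(triethylsilyl) ether (1R,5R,6S,9R,10S)
Conditions: Et3SiOTf, 2,6-lutidine, CH2Cl2, −78 °C → rt
Reagents that add atoms: triethylsilyl trifluoromethanesulfonate, CC[Si](CC)(CC)OS(=O)(=O)C(F)(F)F
Why: Silyl triflate and 2,6-lutidine silylate both the secondary allylic and the hindered tertiary hydroxyl, which removes every internal nucleophile before the primary iodide is made.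

Step 13
Reactants: 19 C5,C9-bis(triethylsilyl) ether
Product: 20 primary C2 alcohol (1R,5R,6S,9R,10S)
Conditions: DDQ, CH2Cl2–pH 7 phosphate buffer, 0 °C
Reagents that add atoms: none
Why: Oxidative cleavage of the 4-methoxybenzyl ether by DDQ through the benzylic oxocarbenium ion is orthogonal to the three silyl ethers and the alkenyl iodide when buffered.

Step 14
Reactants: 20 primary C2 alcohol
Product: 21 diiodide (1R,5R,6S,9R,10S) with Z-alkenyl iodide at C3 and primary iodide at C2
Conditions: I2, PPh3, imidazole, CH2Cl2, 0 °C → rt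
Reagents that add atoms: iodine, [I][I]
Why: Appel-type iodination through the alkoxyphosphonium iodide converts the only free (primary) hydroxyl into the iodide by SN2 displacement without touching C1.

Step 15
Reactants: 21 diiodide (1R,5R,6S,9R,10S)
Product: 22 bicyclic C3=C4 alkene (1S,5R,6S,9R,10S) with silyl ethers at C1 (t-BuMe2Si), C5 and C9 (Et3Si)
Conditions: NiCl2(dme) (30 mol %), 4,4'-di-tert-butyl-2,2'-bipyridine (30 mol %), Mn powder (4 equiv), NaI (cat.), N,N-dimethylacetamide, 40 °C; 21 added by syringe pump over 12 h to a final 0.005 M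
Reagents that add atoms: none
Why: Proposed new method: zerovalent nickel bound to the bipyridine should insert into the C3–I bond of the Z-alkenyl iodide with retention, a low-valent nickel species should abstract iodine from C2–I to give the primary C2 radical, the divalent alkenylnickel held in the same molecule should capture that radical, and reductive elimination from the resulting trivalent nickel centre forms C2–C3 while manganese returns nickel to its low-valent state; the closest known reaction type is the intermolecular nickel-catalysed reductive cross-electrophile coupling of alkenyl halides with primary alkyl halides under the same NiCl2(dme)/bipyridine/Mn conditions. The seven-membered ring is closed by C(sp2)–C(sp3) reductive elimination from an eight-membered nickelacycle, so that both alkene carbons C3 and C4 end up inside the ring. No stereocentre is formed: C1, C5, C6, C9 and C10 are spectators, and the C3=C4 geometry is that of the Z-iodide fixed in step 11, the only geometry that lets C2 and C5 sit cis. The step needs ring closure to outrun dimerisation, oligomerisation and reduction of the C2 radical, which the tether, the absence of any other alkene within reach of a 5-exo attack, slow addition into a dilute catalyst solution and a high nickel loading should secure. It also needs the C1 oxygen to stay in place, which follows from the radical (not carbanionic) character at C2 and from manganese, which does not convert the primary iodide into a β-silyloxy organometallic.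

Step 16
Reactants: 22 bicyclic tris(silyl) ether
Product: 23 bicyclic triol (1S,5R,6S,9R,10S)
Conditions: Bu4NF, THF, rt → 45 °C
Reagents that add atoms: none
Why: Fluoride cleaves all three silyl ethers, and no base-sensitive group is present at this stage.

Step 17
Reactants: 23 bicyclic triol
Product: 24 enone diol (1S,6S,9R,10S)
Conditions: MnO2 (activated, excess), CH2Cl2, rt
Reagents that add atoms: none
Why: MnO2 should oxidise only the allylic C5 carbinol (either epimer) to the enone and leave the non-allylic secondary C1 and the tertiary C9 hydroxyls, which removes the C5 stereocentre.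

Step 18
Reactants: 24 enone diol; 25 3,4-dimethoxybenzoyl chloride
Product: 26 target CNP0111132.1 (1S,6S,9R,10S)
Conditions: DMAP, Et3N, CH2Cl2, 0 °C → rt
Reagents that add atoms: none
Why: DMAP-catalysed acylation with the acid chloride esterifies the secondary C1 hydroxyl with retention, while the hindered tertiary C9 hydroxyl should not react.

## Compound list

1 | 3-methylcyclopent-2-en-1-one | CC1=CC(=O)CC1 | starting material
2 | (S)-3-methylcyclopent-2-en-1-ol | CC1=C[C@@H](O)CC1 | intermediate
3 | 1-bromobut-2-yne | CC#CCBr | starting material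
4 | (S)-3-(but-2-yn-1-yloxy)-1-methylcyclopent-1-ene | CC#CCO[C@@H]1C=C(C)CC1 | intermediate
5 | lithiated propargylic ether of 4 (lithium on the OCH carbon next to the alkyne; not isolated) | CC#CC([Li])O[C@@H]1C=C(C)CC1 | intermediate
6 | (1S)-1-[(1R)-1-methylcyclopent-2-en-1-yl]but-2-yn-1-ol (5S,6R) | CC#C[C@@H](O)[C@@]1(C)C=CCC1 | intermediate
7 | triethylsilyl ether of 6 (5S,6R) | CC#C[C@@H](O[Si](CC)(CC)CC)[C@@]1(C)C=CCC1 | intermediate
8 | (4R)-4-methyl-4-[(1S)-1-(triethylsilyloxy)but-2-yn-1-yl]cyclopent-2-en-1-one | CC#C[C@@H](O[Si](CC)(CC)CC)[C@@]1(C)C=CC(=O)C1 | intermediate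
9 | 2-[(4-methoxybenzyl)oxy]acetaldehyde | COc1ccc(COCC=O)cc1 | starting material
10 | lithium dienolate of 8 (C9–OLi, C9=C10; not isolated) | CC#C[C@@H](O[Si](CC)(CC)CC)[C@@]1(C)C=CC(O[Li])=C1 | intermediate
11 | (4S,5S)-5-[(1R)-1-hydroxy-2-[(4-methoxybenzyl)oxy]ethyl]-4-methyl-4-[(1S)-1-(triethylsilyloxy)but-2-yn-1-yl]cyclopent-2-en-1-one (anti-aldol; 1R,5S,6S,10S) | CC#C[C@@H](O[Si](CC)(CC)CC)[C@@]1(C)C=CC(=O)[C@@H]1[C@@H](O)COCc1ccc(OC)cc1 | intermediate
12 | C1 tert-butyldimethylsilyl ether of 11 (1R,5S,6S,10S) | CC#C[C@@H](O[Si](CC)(CC)CC)[C@@]1(C)C=CC(=O)[C@@H]1[C@@H](O[Si](C)(C)C(C)(C)C)COCc1ccc(OC)cc1 | intermediate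
13 | saturated cyclopentanone (C9 ketone; 1R,5S,6S,10S) | CC#C[C@@H](O[Si](CC)(CC)CC)[C@@]1(C)CCC(=O)[C@@H]1[C@@H](O[Si](C)(C)C(C)(C)C)COCc1ccc(OC)cc1 | intermediate
14 | isopropylmagnesium chloride | CC(C)[Mg]Cl | starting material
15 | tertiary C9 alcohol with isopropyl trans to the C10 chain (1R,5S,6S,9R,10S) | CC#C[C@@H](O[Si](CC)(CC)CC)[C@@]1(C)CC[C@@](O)(C(C)C)[C@@H]1[C@@H](O[Si](C)(C)C(C)(C)C)COCc1ccc(OC)cc1 | intermediate
16 | C5,C9-diol (propargylic C5–OH free; 1R,5S,6S,9R,10S) | CC#C[C@@H](O)[C@@]1(C)CC[C@@](O)(C(C)C)[C@@H]1[C@@H](O[Si](C)(C)C(C)(C)C)COCc1ccc(OC)cc1 | intermediate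
17 | cyclic sodium alkenylalanate (O–Al–C3=C4–C5 ring; idealised, C9 oxygen drawn as OH; not isolated) | CC1=C[C@H]([C@@]2(C)CC[C@@](O)(C(C)C)[C@@H]2[C@@H](O[Si](C)(C)C(C)(C)C)COCc2ccc(OC)cc2)O[Al-]1(OCCOC)OCCOC.[Na+] | intermediate
18 | Z-iodoalkene diol (iodine on C3 cis to C5; 1R,5R,6S,9R,10S) | C/C(I)=C/[C@@H](O)[C@@]1(C)CC[C@@](O)(C(C)C)[C@@H]1[C@@H](O[Si](C)(C)C(C)(C)C)COCc1ccc(OC)cc1 | intermediate
19 | C5,C9-bis(triethylsilyl) ether of 18 (1R,5R,6S,9R,10S) | C/C(I)=C/[C@@H](O[Si](CC)(CC)CC)[C@@]1(C)CC[C@@](O[Si](CC)(CC)CC)(C(C)C)[C@@H]1[C@@H](O[Si](C)(C)C(C)(C)C)COCc1ccc(OC)cc1 | intermediate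
20 | primary C2 alcohol (1R,5R,6S,9R,10S) | C/C(I)=C/[C@@H](O[Si](CC)(CC)CC)[C@@]1(C)CC[C@@](O[Si](CC)(CC)CC)(C(C)C)[C@@H]1[C@@H](O[Si](C)(C)C(C)(C)C)CO | intermediate
21 | diiodide, precursor of the key step: trans-cyclopentane with the Z-3-iodo-1-(triethylsilyloxy)but-2-enyl chain on C6 and the 1-(tert-butyldimethylsilyloxy)-2-iodoethyl chain on C10 (1R,5R,6S,9R,10S) | I/C(C)=C\[C@@H](O[Si](CC)(CC)CC)[C@@]1(C)CC[C@@](O[Si](CC)(CC)CC)(C(C)C)[C@@H]1[C@H](CI)O[Si](C)(C)C(C)(C)C | intermediate
22 | bicyclic C3=C4 alkene with silyl ethers at C1, C5 and C9, product of the key step (1S,5R,6S,9R,10S) | CC(C)(C)[Si](C)(C)O[C@H]2CC(C)=C[C@@H](O[Si](CC)(CC)CC)[C@@]3(C)CC[C@@](O[Si](CC)(CC)CC)(C(C)C)[C@H]23 | intermediate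
23 | bicyclic triol (1S,5R,6S,9R,10S) | O[C@H]2CC(C)=C[C@@H](O)[C@@]3(C)CC[C@@](O)(C(C)C)[C@H]23 | intermediate
24 | enone diol (C5 ketone, C1 and C9 hydroxyls; 1S,6S,9R,10S) | O[C@H]2CC(C)=CC(=O)[C@@]3(C)CC[C@@](O)(C(C)C)[C@H]23 | intermediate
25 | 3,4-dimethoxybenzoyl chloride | COc1ccc(C(Cl)=O)cc1OC | starting material
26 | CNP0111132.1, the C1 3,4-dimethoxybenzoate of 24 (1S,6S,9R,10S) | COc1ccc(C(=O)O[C@H]2CC(C)=CC(=O)[C@@]3(C)CC[C@@](O)(C(C)C)[C@H]23)cc1OC | target

## Step count and risks

Total step count: 18. Longest linear sequence: 18 steps (from 1; compounds 3, 9, 14 and 25 are bought).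

Steps most likely to fail:

1. Step 15 (Proposed new method). The C2 radical may be reduced or may dimerise before the tethered alkenylnickel captures it, intermolecular coupling may give oligomers, the alkenylnickel may lose its Z geometry or be protonated, or the radical may attack C4 in a 6-exo mode. The fallback uses known chemistry and a different ring closure, ring-closing metathesis at C3=C4; it sets out from 15 and comes back at 22. Semi-hydrogenation of the alkyne of 15 (H2, Pd on CaCO3 poisoned with Pb(OAc)2, quinoline, EtOAc) should give the (Z)-propenyl carbinol F1. Et3SiOTf and 2,6-lutidine then cover the C9 hydroxyl to give the bis(triethylsilyl) ether F2. DDQ removes the 4-methoxybenzyl group to give the primary alcohol F3, and I2/PPh3/imidazole gives the primary iodide F4. Copper-catalysed alkylation of isopropenylmagnesium bromide (CuI cat., THF, −20 → 0 °C) gives the 2-methylallyl diene F5. Ring-closing metathesis with the second-generation Hoveyda–Grubbs catalyst (C31H38Cl2N2ORu, toluene, 80 °C, dilute) joins C3 and C4 with loss of propene and gives 22, after which steps 16–18 follow unchanged.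

2. Step 6. Simple diastereoselection of the lithium aldol may be weak (syn adduct at C1), the aldehyde may attack the enolate face syn to the C5 chain, or the adduct may undergo retro-aldol on work-up. The fallback moves stereocontrol from the lithium enolate to a covalently bound boron enolate formed by soft enolisation; it sets out from 8 and comes back at 11. Enolisation of 8 with (c-C6H11)2BCl and Et3N (Et2O, −78 → 0 °C) gives the dicyclohexylboron dienolate F6. This should add 9 at −78 °C through a compact boron-centred chair to give the boron aldolate F7 with the anti relationship. Buffered oxidative work-up (H2O2, MeOH, pH 7, 0 °C) frees 11.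

3. Step 3. A [1,2]-shift may compete, the base may deprotonate the alkyne methyl or the ring C8–H instead of the OCH2 group, or chirality transfer to C6 may be incomplete. The fallback makes the carbanion regiospecifically by tin–lithium exchange and forms the C5–C4 bond in a separate step; it sets out from 2 and comes back at 6. O-Alkylation of 2 with Bu3SnCH2I (KH, THF, 0 °C → rt) gives the stannylmethyl ether F8. n-BuLi (THF, −78 °C) gives the lithiomethyl ether F9, which rearranges ([2,3]-Wittig, Wittig–Still variant) to (R)-(1-methylcyclopent-2-en-1-yl)methanol F10. Dess–Martin periodinane (CH2Cl2, 0 °C) gives (R)-1-methylcyclopent-2-ene-1-carbaldehyde F11. Prop-1-ynylmagnesium bromide (THF, −78 °C) gives 6 together with its C5 epimer F12; both can be used because C5 is oxidised in step 17.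

Further compounds

F1 | step 15 | (Z)-propenyl carbinol from semi-hydrogenation of 15 (C5–OSiEt3, C9–OH) | C/C=C\[C@@H](O[Si](CC)(CC)CC)[C@@]1(C)CC[C@@](O)(C(C)C)[C@@H]1[C@@H](O[Si](C)(C)C(C)(C)C)COCc1ccc(OC)cc1
F2 | step 15 | C5,C9-bis(triethylsilyl) ether of F1 | C/C=C\[C@@H](O[Si](CC)(CC)CC)[C@@]1(C)CC[C@@](O[Si](CC)(CC)CC)(C(C)C)[C@@H]1[C@@H](O[Si](C)(C)C(C)(C)C)COCc1ccc(OC)cc1
F3 | step 15 | primary C2 alcohol from F2 | C/C=C\[C@@H](O[Si](CC)(CC)CC)[C@@]1(C)CC[C@@](O[Si](CC)(CC)CC)(C(C)C)[C@@H]1[C@@H](O[Si](C)(C)C(C)(C)C)CO
F4 | step 15 | primary C2 iodide from F3 | C/C=C\[C@@H](O[Si](CC)(CC)CC)[C@@]1(C)CC[C@@](O[Si](CC)(CC)CC)(C(C)C)[C@@H]1[C@@H](O[Si](C)(C)C(C)(C)C)CI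
F5 | step 15 | 2-methylallyl diene for ring-closing metathesis | C/C=C\[C@@H](O[Si](CC)(CC)CC)[C@@]1(C)CC[C@@](O[Si](CC)(CC)CC)(C(C)C)[C@@H]1[C@@H](O[Si](C)(C)C(C)(C)C)CC(C)=C
F6 | step 6 | dicyclohexylboron dienolate of 8 | CC#C[C@@H](O[Si](CC)(CC)CC)[C@@]1(C)C=CC(OB(C2CCCCC2)C2CCCCC2)=C1
F7 | step 6 | dicyclohexylboron aldolate of 11 | CC#C[C@@H](O[Si](CC)(CC)CC)[C@@]1(C)C=CC(=O)[C@@H]1[C@@H](OB(C2CCCCC2)C2CCCCC2)COCc1ccc(OC)cc1
F8 | step 3 | tributyl{[(S)-3-methylcyclopent-2-en-1-yl]oxymethyl}stannane | CCCC[Sn](CCCC)(CCCC)CO[C@@H]1C=C(C)CC1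
F9 | step 3 | lithiomethyl ether of 2 | [Li]CO[C@@H]1C=C(C)CC1
F10 | step 3 | (R)-(1-methylcyclopent-2-en-1-yl)methanol | OC[C@@]1(C)C=CCC1
F11 | step 3 | (R)-1-methylcyclopent-2-ene-1-carbaldehyde | O=C[C@@]1(C)C=CCC1
F12 | step 3 | C5 epimer of 6 (5R,6R) | CC#C[C@H](O)[C@@]1(C)C=CCC1
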